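**Strategy.** Numbering: ring C1 (bears the side chain), C2 (CH2), C3–C4 (oxirane, methyl on C4), C5 and C6 (ester carbons); chain C7(=CH2), C8–C11. The cyclohexane ring is disconnected at C1–C2 and C5–C6 into silyl dienol ether 2 (C2–C5) and cyclobutenone 5 (C6, C1, C7, C8). One enantioselective Diels–Alder reaction forms both bonds and exploits the all-cis C5–O/C6–O/C1–C7 array of that ring. The four-membered ketone is a temporary ring: Baeyer–Villiger oxidation turns its C6–C8 bond into C6–O with retention, and the cis-fused lactone is unfolded into the C7(=CH2)–C8(O) chain. Allylation, metathesis, site-by-site angeloylation and two epoxidations complete the synthesis.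

Key step: step 4

Remark (assumption): the sense of induction of the oxazaborolidinium catalyst with cyclobutenone is assumed to be that which gives 6. If the (R)-catalyst gave the mirror-image adduct, the (S)-catalyst would be used. Target numbering (C1–C11) is used for all intermediates.

**Step 1**
Reactants: 1 (E)-2-methylbut-2-enal (tiglic aldehyde)
Product: 2 tert-butyl(dimethyl){[(1E)-2-methylbuta-1,3-dien-1-yl]oxy}silane
Conditions: TBSOTf, Et3N, Et2O, 0 °C → rt
Reagents that add atoms: tert-butyldimethylsilyl triflate, CC(C)(C)[Si](C)(C)OS(=O)(=O)C(F)(F)F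
Why: Soft enolisation (O-silylation of the enal, then γ-deprotonation by the amine) should give the silyl dienol ether; the s-trans enal leads mainly to the 1E isomer, and the minor 1Z isomer cannot reach the s-cis geometry needed in step 4.

**Step 2**
Reactants: 3 3-oxocyclobutane-1-carboxylic acid
Product: 4 3-bromocyclobutan-1-one
Conditions: HgO, Br2, MgSO4, CH2Cl2, reflux
Reagents that add atoms: bromine, BrBr
Why: Cristol–Firth variant of the Hunsdiecker reaction: the mercury carboxylate forms an acyl hypobromite whose radical decarboxylation and bromine capture should give the bromide; no stereocenter is involved.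

**Step 3**
Reactants: 4 3-bromocyclobutan-1-one
Product: 5 cyclobut-2-en-1-one
Conditions: n-Bu3N, rt; vacuum transfer into a −78 °C trap; kept as a cold CH2Cl2 solution
Reagents that add atoms: none
Why: E1cB dehydrobromination of the β-bromo ketone by the tertiary amine; the volatile enone is separated from the ammonium salt by vacuum transfer because it polymerises with bases.

**Step 4**
Reactants: 2 silyl dienol ether; 5 cyclobut-2-en-1-one
Product: 6 (1R,5S,6S)-5-[(tert-butyldimethylsilyl)oxy]-4-methylbicyclo[4.2.0]oct-3-en-7-one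
Conditions: (R)-3,3-diphenyl-1-(o-tolyl)-oxazaborolidine (from (R)-diphenylprolinol) protonated with HNTf2 (20 mol %), CH2Cl2, −78 °C
Reagents that add atoms: none
Why: The protonated oxazaborolidine binds the carbonyl of 5 and lowers its LUMO, so the silyl dienol ether adds in a concerted, asynchronous normal-demand [4+2] cycloaddition; the closest known reactions are Lewis-acid-promoted Diels–Alder reactions of cyclobutenone with oxygenated dienes and oxazaborolidinium-catalysed cycloadditions of cycloalkenones. The six-membered ring closes by suprafacial [4π+2π] bonding of the diene termini C2 and C5 to the enone carbons C1 and C6, the cyclobutanone surviving as a cis-fused temporary ring. Regiochemistry (C2, the terminus of largest HOMO coefficient, to the β-carbon C1; the oxygenated terminus C5 to the α-carbon C6) follows from the 1-silyloxy donor, which outweighs the 2-methyl group. C5 is set relative to C6 by the E geometry of the diene together with the endo transition state that cyclobutenone favours strongly, and the cis C6–C1 relationship is enforced by the ring of the dienophile, so the C5–O, C6–C8 and C1–C7 bonds should end up on one face. The absolute configuration is controlled by the catalyst, which shields one π-face of the coordinated enone. The step needs ortho regio-, endo and facial selectivity; the first two are secured by the substrate pair (donor at C5, cyclic Z-dienophile with a single carbonyl), the third by the catalyst.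

**Step 5**
Reactants: 6 bicyclic cyclobutanone
Product: 7 (3aR,7R,7aS)-7-[(tert-butyldimethylsilyl)oxy]-6-methyl-3a,4,7,7a-tetrahydro-1-benzofuran-2(3H)-one
Conditions: 30% H2O2, NaOH, THF/MeOH/H2O, 0 °C; then 1 M HCl to pH 3
Reagents that add atoms: hydrogen peroxide, OO
Why: Baeyer–Villiger oxidation: hydroperoxide adds to the strained cyclobutanone far faster than it attacks the isolated alkene, and the more substituted bridgehead carbon C6 migrates with retention, so the C6–O bond should appear on the face that C8 occupied; acidification recloses any opened hydroxy acid.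

**Step 6**
Reactants: 7 silyloxy lactone
Product: 10 (3aR,7R,7aS)-7-[(tert-butyldimethylsilyl)oxy]-6-methyl-3-methylidene-3a,4,7,7a-tetrahydro-1-benzofuran-2(3H)-one, via Mannich base 8 (not isolated), via trimethylammonium iodide 9 (not isolated)
Conditions: LiN(i-Pr)2, THF, −78 °C; Me2N=CH2 I, −78 °C → rt; MeI (excess), rt; then sat. aq NaHCO3, rt
Reagents that add atoms: Eschenmoser's salt, C[N+](C)=C.[I-]
Why: Mannich reaction of the lactone lithium enolate with the iminium salt, N-methylation and E1cB loss of trimethylamine (α-methylenation through Eschenmoser's salt) should give the exocyclic alkene C7=CH2; the new C7 centre of 8 and 9 is destroyed and the ring-fusion centres are not enolisable.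

**Step 7**
Reactants: 10 silyloxy methylene lactone
Product: 11 (3aR,7R,7aS)-7-[(tert-butyldimethylsilyl)oxy]-6-methyl-3-methylidene-2,3,3a,4,7,7a-hexahydro-1-benzofuran-2-ol (lactol, anomeric mixture at C8)
Conditions: i-Bu2AlH (1.2 equiv), CH2Cl2, −78 °C; aq potassium sodium tartrate
Reagents that add atoms: none
Why: Partial reduction of the lactone by 1,2-addition of i-Bu2AlH; the aluminium hemiacetal is stable at −78 °C and should give the lactol after work-up, while the silyl ether and both alkenes are untouched.

**Step 8**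
Reactants: 11 lactol
Product: 12 (1S,2R,6R)-2-[(tert-butyldimethylsilyl)oxy]-6-[(3S)-3-hydroxyhexa-1,5-dien-2-yl]-3-methylcyclohex-3-en-1-ol (allyl diol)
Conditions: (−)-Ipc2B(allyl) (from (+)-α-pinene, salt-free, 2.5 equiv), Et2O, −78 → −20 °C; then NaOH, H2O2
Reagents that add atoms: B-allyldiisopinocampheylborane, C=CCB([C@@H]1C[C@@H]2C[C@H]([C@H]1C)C2(C)C)[C@@H]1C[C@@H]2C[C@H]([C@H]1C)C2(C)C
Why: Brown allylation of the hydroxy enal in equilibrium with the lactol through a chair Zimmerman–Traxler transition state; the (+)-α-pinene-derived reagent attacks the Si face of the aldehyde and should set C8 as S under reagent control, and oxidative work-up cleaves the borinate esters.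

**Step 9**
Reactants: 12 allyl diol
Product: 13 (1S,2R,6R)-2-[(tert-butyldimethylsilyl)oxy]-6-[(3S)-3-hydroxy-6-methylhepta-1,5-dien-2-yl]-3-methylcyclohex-3-en-1-ol (prenyl diol)
Conditions: 2-methylbut-2-ene (large excess), second-generation Hoveyda–Grubbs catalyst RuCl2(H2IMes)(=CH-C6H4-2-OiPr) (5 mol %), CH2Cl2, 40 °C
Reagents that add atoms: 2-methylbut-2-ene, CC=C(C)C
Why: Olefin cross-metathesis: only the monosubstituted alkene initiates readily, the 1,1-disubstituted C7=CH2 and the trisubstituted ring alkene remain, and isopropylidene transfer from the excess trisubstituted olefin should give the prenyl terminus.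

**Step 10**
Reactants: 13 prenyl diol; 14 angelic acid [(Z)-2-methylbut-2-enoic acid]
Product: 15 (3S)-2-[(1R,5R,6S)-5-[(tert-butyldimethylsilyl)oxy]-6-hydroxy-4-methylcyclohex-3-en-1-yl]-6-methylhepta-1,5-dien-3-yl (2Z)-2-methylbut-2-enoate (C8 mono-angelate)
Conditions: 14 (1.1 equiv), 2,4,6-trichlorobenzoyl chloride (1.1 equiv), Et3N, toluene, rt, filtered from Et3NHCl; then 13, 60 °C (no DMAP)
Reagents that add atoms: none
Why: Yamaguchi-type esterification through the mixed anhydride, which the alcohol attacks at the less hindered angeloyl carbonyl; the acyclic allylic C8 hydroxyl is far more accessible than the ring C6 hydroxyl flanked by the cis C5 silyl ether and the branched C1 substituent, the absence of a nucleophilic catalyst should keep the Z geometry, and any C6 ester or diester that forms converges on 16 in step 11.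

**Step 11**
Reactants: 15 C8 mono-angelate; 14 angelic acid
Product: 16 C6,C8-bis-angelate (15 with the C6 hydroxyl also as (2Z)-2-methylbut-2-enoate; C5 silyl ether retained; C1 R, C5 R, C6 S, C8 S)
Conditions: 14 (3 equiv), 2,4,6-trichlorobenzoyl chloride (3 equiv), Et3N, toluene, rt, filtered from Et3NHCl; then 15, 80 °C (no DMAP)
Reagents that add atoms: none
Why: The same mixed-anhydride (Yamaguchi-type) esterification under more forcing conditions should acylate the hindered ring hydroxyl at C6; no stereocenter is touched and the Z geometry should persist without nucleophilic catalyst.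

**Step 12**
Reactants: 16 silyl bis-angelate
Product: 17 allylic alcohol bis-angelate (16 with the C5 hydroxyl free; C1 R, C5 R, C6 S, C8 S)
Conditions: HF·pyridine, pyridine, THF, 0 °C → rt
Reagents that add atoms: none
Why: Fluoride-induced cleavage of the silyl ether under buffered acidic conditions, which should leave the angelates and the alkenes intact and should not promote acyl migration.

**Step 13**
Reactants: 17 allylic alcohol bis-angelate
Product: 18 epoxy alcohol bis-angelate (C3–C4 oxirane cis to the C5 hydroxyl, the C6 ester and the C1 side chain; C1 R, C3 R, C5 S, C6 S, C8 S)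
Conditions: VO(acac)2 (5 mol %), t-BuOOH (decane), CH2Cl2, 0 °C → rt
Reagents that add atoms: tert-butyl hydroperoxide, CC(C)(C)OO
Why: Vanadium-catalysed hydroxyl-directed epoxidation: the peroxide bound to the vanadate ester of the C5 alkoxide is delivered to the same face of the C3=C4 bond, which should set C3 and C4 with the oxirane cis to the C5 hydroxyl, while the prenyl alkene, the C7 methylene and the enoates, none of which has a free allylic hydroxyl, react far more slowly.

**Step 14**
Reactants: 18 epoxy alcohol bis-angelate; 14 angelic acid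
Product: 19 tris-angelate (C5, C6 and C8 esters; prenyl side chain; ring all-cis, C8 S)
Conditions: 14 (4 equiv), 2,4,6-trichlorobenzoyl chloride (4 equiv), Et3N, toluene, rt, filtered from Et3NHCl; then 18, 75 °C (no DMAP)
Reagents that add atoms: none
Why: Yamaguchi-type esterification of the last free hydroxyl through the pre-formed, salt-free mixed anhydride; the absence of chloride, acid chloride and nucleophilic catalyst should spare the oxirane and keep the Z geometry, and no stereocenter is touched.

**Step 15**
Reactants: 19 tris-angelate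
Product: 20 CNP0258231.4 (target)
Conditions: D-fructose-derived Shi ketone (30 mol %), Oxone (2KHSO5·KHSO4·K2SO4), K2CO3, Bu4NHSO4, MeCN/dimethoxymethane/aq borate buffer (pH 10.5), 0 °C
Reagents that add atoms: potassium peroxymonosulfate, [K+].[O-]S(=O)(=O)OO
Why: Shi epoxidation: the dioxirane generated from the D-fructose-derived ketone reacts through a spiro transition state fastest with the electron-rich trisubstituted prenyl alkene and should set C10 as R; the allylic 1,1-disubstituted alkene and the enoate double bonds are much slower.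

**Compound list**

1 | (E)-2-methylbut-2-enal | C/C=C(\C)C=O | starting material
2 | tert-butyl(dimethyl){[(1E)-2-methylbuta-1,3-dien-1-yl]oxy}silane | C=C/C(C)=C/O[Si](C)(C)C(C)(C)C | intermediate
3 | 3-oxocyclobutane-1-carboxylic acid | O=C1CC(C1)C(=O)O | starting material
4 | 3-bromocyclobutan-1-one | O=C1CC(Br)C1 | intermediate
5 | cyclobut-2-en-1-one | O=C1C=CC1 | intermediate
6 | (1R,5S,6S)-5-[(tert-butyldimethylsilyl)oxy]-4-methylbicyclo[4.2.0]oct-3-en-7-one | O=C1C[C@H]2CC=C(C)[C@@H](O[Si](C)(C)C(C)(C)C)[C@H]21 | intermediate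
7 | (3aR,7R,7aS)-7-[(tert-butyldimethylsilyl)oxy]-6-methyl-3a,4,7,7a-tetrahydro-1-benzofuran-2(3H)-one | O=C1C[C@H]2CC=C(C)[C@@H](O[Si](C)(C)C(C)(C)C)[C@H]2O1 | intermediate
8 | Mannich base: 3-[(dimethylamino)methyl] derivative of 7 (C7 epimers) | O=C1C(CN(C)C)[C@H]2CC=C(C)[C@@H](O[Si](C)(C)C(C)(C)C)[C@H]2O1 | intermediate
9 | trimethylammonium iodide of 8 | O=C1C(C[N+](C)(C)C)[C@H]2CC=C(C)[C@@H](O[Si](C)(C)C(C)(C)C)[C@H]2O1.[I-] | intermediate
10 | (3aR,7R,7aS)-7-[(tert-butyldimethylsilyl)oxy]-6-methyl-3-methylidene-3a,4,7,7a-tetrahydro-1-benzofuran-2(3H)-one | O=C1C(=C)[C@H]2CC=C(C)[C@@H](O[Si](C)(C)C(C)(C)C)[C@H]2O1 | intermediate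
11 | (3aR,7R,7aS)-7-[(tert-butyldimethylsilyl)oxy]-6-methyl-3-methylidene-2,3,3a,4,7,7a-hexahydro-1-benzofuran-2-ol (lactol, anomeric mixture) | OC1C(=C)[C@H]2CC=C(C)[C@@H](O[Si](C)(C)C(C)(C)C)[C@H]2O1 | intermediate
12 | (1S,2R,6R)-2-[(tert-butyldimethylsilyl)oxy]-6-[(3S)-3-hydroxyhexa-1,5-dien-2-yl]-3-methylcyclohex-3-en-1-ol | C=C([C@H](CC=C)O)[C@H]1CC=C(C)[C@@H](O[Si](C)(C)C(C)(C)C)[C@H]1O | intermediate
13 | (1S,2R,6R)-2-[(tert-butyldimethylsilyl)oxy]-6-[(3S)-3-hydroxy-6-methylhepta-1,5-dien-2-yl]-3-methylcyclohex-3-en-1-ol | C=C([C@H](CC=C(C)C)O)[C@H]1CC=C(C)[C@@H](O[Si](C)(C)C(C)(C)C)[C@H]1O | intermediate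
14 | angelic acid, (Z)-2-methylbut-2-enoic acid | C/C=C(/C)C(=O)O | starting material
15 | (3S)-2-[(1R,5R,6S)-5-[(tert-butyldimethylsilyl)oxy]-6-hydroxy-4-methylcyclohex-3-en-1-yl]-6-methylhepta-1,5-dien-3-yl (2Z)-2-methylbut-2-enoate | C=C([C@H](CC=C(C)C)OC(=O)/C(C)=C\C)[C@H]1CC=C(C)[C@@H](O[Si](C)(C)C(C)(C)C)[C@H]1O | intermediate
16 | C6,C8-bis-angelate of 13, C5 silyl ether retained (C1 R, C5 R, C6 S, C8 S) | C=C([C@H](CC=C(C)C)OC(=O)/C(C)=C\C)[C@H]1CC=C(C)[C@@H](O[Si](C)(C)C(C)(C)C)[C@H]1OC(=O)/C(C)=C\C | intermediate
17 | allylic alcohol bis-angelate: 16 with free C5 hydroxyl (C1 R, C5 R, C6 S, C8 S) | C=C([C@H](CC=C(C)C)OC(=O)/C(C)=C\C)[C@H]1CC=C(C)[C@@H](O)[C@H]1OC(=O)/C(C)=C\C | intermediate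
18 | epoxy alcohol bis-angelate: C3–C4 oxirane of 17, cis to C5–OH, C6–O and the C1 side chain (C1 R, C3 R, C5 S, C6 S, C8 S) | C=C([C@H](CC=C(C)C)OC(=O)/C(C)=C\C)[C@H]1C[C@H]2O[C@@]2(C)[C@@H](O)[C@H]1OC(=O)/C(C)=C\C | intermediate
19 | tris-angelate: C5 angelate of 18, prenyl side chain | C=C([C@H](CC=C(C)C)OC(=O)/C(C)=C\C)[C@H]1C[C@H]2O[C@@]2(C)[C@@H](OC(=O)/C(C)=C\C)[C@H]1OC(=O)/C(C)=C\C | intermediate
20 | CNP0258231.4 | C=C([C@H](C[C@H]1OC1(C)C)OC(=O)/C(C)=C\C)[C@H]1C[C@H]2O[C@@]2(C)[C@@H](OC(=O)/C(C)=C\C)[C@H]1OC(=O)/C(C)=C\C | target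

**Totals.** Total step count: 15. Longest linear sequence: 14 steps (3 → 20, steps 2–15).

**Steps most likely to fail, with fallbacks**

1. Step 4. What may go wrong: acid-induced decomposition of the silyl dienol ether or of cyclobutenone before cycloaddition, or insufficient facial discrimination by the catalyst. Fallback (sets out from 2 and 5, comes back at 7): the cycloaddition is run without a chiral catalyst (ZnCl2, CH2Cl2, 0 °C) to give racemic 6 F1. Baeyer–Villiger oxidation as in step 5 gives racemic 7 F2, and HF·pyridine gives the racemic hydroxy lactone F3. Lipase-catalysed acetylation (Burkholderia cepacia lipase, vinyl acetate, t-BuOMe) is assumed to leave the (3aR,7R,7aS) hydroxy lactone F4 and to convert its enantiomer into the acetate F5. Silylation of F4 (TBSCl, imidazole, DMF) returns to 7.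

2. Step 8. What may go wrong: slow opening of the lactol and consumption of the borane by the lactol hydroxyl, with erosion of reagent control at C8. Fallback (sets out from 11, comes back at 12): a hydroxyl-tolerant Barbier allylation (In powder, allyl bromide, THF/H2O, rt) acts on the lactol directly and should give 12 together with the C8 epimer of 12 F6. The two diastereomers are separated by chromatography.

3. Step 14. What may go wrong: incomplete acylation of the hindered C5 hydroxyl next to the oxirane, or Z→E isomerisation of the angeloyl group at the temperature needed. Fallback (sets out from 18, comes back at 19): the alcohol is esterified with the small acid 2-[bis(2,2,2-trifluoroethoxy)phosphoryl]propanoic acid (DCC, DMAP, CH2Cl2) to give the C5 phosphonopropanoate F7. A Still–Gennari olefination with acetaldehyde (KN(SiMe3)2, 18-crown-6, THF, −78 °C) then builds the Z-configured 2-methylbut-2-enoate on the substrate and gives 19.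

**Further compounds**

F1 | step 4 | racemic 6 | O=C1C[C@H]2CC=C(C)[C@@H](O[Si](C)(C)C(C)(C)C)[C@H]21.O=C1C[C@@H]2CC=C(C)[C@H](O[Si](C)(C)C(C)(C)C)[C@@H]21
F2 | step 4 | racemic 7 | O=C1C[C@H]2CC=C(C)[C@@H](O[Si](C)(C)C(C)(C)C)[C@H]2O1.O=C1C[C@@H]2CC=C(C)[C@H](O[Si](C)(C)C(C)(C)C)[C@@H]2O1
F3 | step 4 | racemic 7-hydroxy-6-methyl-3a,4,7,7a-tetrahydro-1-benzofuran-2(3H)-one (all-cis) | O=C1C[C@H]2CC=C(C)[C@@H](O)[C@H]2O1.O=C1C[C@@H]2CC=C(C)[C@H](O)[C@@H]2O1
F4 | step 4 | (3aR,7R,7aS)-7-hydroxy-6-methyl-3a,4,7,7a-tetrahydro-1-benzofuran-2(3H)-one | O=C1C[C@H]2CC=C(C)[C@@H](O)[C@H]2O1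
F5 | step 4 | (3aS,7S,7aR)-6-methyl-2-oxo-2,3,3a,4,7,7a-hexahydro-1-benzofuran-7-yl acetate | O=C1C[C@@H]2CC=C(C)[C@H](OC(C)=O)[C@@H]2O1
F6 | step 8 | C8 epimer of 12 | C=C([C@@H](CC=C)O)[C@H]1CC=C(C)[C@@H](O[Si](C)(C)C(C)(C)C)[C@H]1O
F7 | step 14 | C5 2-[bis(2,2,2-trifluoroethoxy)phosphoryl]propanoate of 18 | C=C([C@H](CC=C(C)C)OC(=O)/C(C)=C\C)[C@H]1C[C@H]2O[C@@]2(C)[C@@H](OC(=O)C(C)P(=O)(OCC(F)(F)F)OCC(F)(F)F)[C@H]1OC(=O)/C(C)=C\C
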